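## Retrosynthetic overview

1. 27 (7-epi-clusianone) ⇐ methyl enol ether 26 ⇐ allyl compound 24 (cross-metathesis) ⇐ allylic acetate 23 (palladium/formate reduction) ⇐ vinyl carbinol 21.
2. 21 ⇐ adamantanol 17: retro-aldol cleavage of C3–C10 releases the 7-endo aldehyde, which is vinylated at once; the cage stores the endo C7 configuration.
3. 17 ⇐ clusiaphenone B 6 + acetoxy enal 14: intermolecular Michael addition–elimination (C5–C6, enantio-determining in a chiral ion pair), then intramolecular Michael (C1–C8) and aldol (C3–C10).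
4. 6 ⇐ phloroglucinol + benzoyl chloride + prenyl bromide; 14 ⇐ acrolein diethyl acetal + acetone.
5. Ring order: the arene supplies ring C1–C2–C3–C4–C5–C9; ring C5–C6–C7–C8–C1–C9 closes in the annulation; a third, temporary ring (C3–C10–C7) is closed by aldol and reopened.

Numbering used throughout: C1 = bridgehead next to C8 (CMe2); C5 = bridgehead next to C6 (CH2); C7 = CH carrying the side chain; C9 = bridging ketone; C10 = the formyl-derived carbon on C7. "Endo" means on the face of the C2–C3–C4 bridge. In this numbering the target is (1S,5R,7S) with the C7 prenyl endo, i.e. 7-epi-clusianone, not clusianone.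

Assumption 1: the cinchoninium catalyst of step 7 is taken to give 17 in the configuration drawn; if it gives the antipode, its pseudoenantiomeric cinchonidinium analogue is used with no other change.

Assumption 2: O-methylation in step 9 is taken to occur at the C4 oxygen (remote from the gem-dimethyl group); the C2 regioisomer would converge on 27 in step 13.

## Route

Step 1
Reactants: 1 phloroglucinol, 2 benzoyl chloride
Product: 3 2,4,6-trihydroxybenzophenone
Conditions: AlCl3 (3.5 equiv), PhNO2, 65 °C; then ice/aq. HCl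
Reagents that add atoms: none
Why: Friedel–Crafts acylation of the symmetrical, highly activated arene, after which the acyl group deactivates the ring against a second acylation; no stereocentre.

Step 2
Reactants: 3 2,4,6-trihydroxybenzophenone, 4 prenyl bromide
Product: 6 clusiaphenone B, via monoprenyl phenol 5 (not isolated)
Conditions: 4 (2.1 equiv), 10 % aq. KOH, 0 °C; then aq. HCl
Reagents that add atoms: none
Why: Phenoxide C-alkylation (SN2) in water, where the hydrogen-bonded oxygens are shielded and the two free ring carbons are prenylated in turn; no stereocentre.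

Step 3
Reactants: 7 acrolein diethyl acetal
Product: 8 2,3-dibromo-1,1-diethoxypropane (racemic)
Conditions: Br2 (1.0 equiv), CH2Cl2, −20 → 0 °C
Reagents that add atoms: bromine, BrBr
Why: Electrophilic anti addition of bromine to the alkene under neutral anhydrous conditions that leave the acetal intact; the racemic stereocentre is destroyed in step 4.

Step 4
Reactants: 8 2,3-dibromo-1,1-diethoxypropane
Product: 9 2-bromo-3,3-diethoxyprop-1-ene
Conditions: t-BuOK (1.05 equiv), THF, −20 → 0 °C
Reagents that add atoms: none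
Why: E2 dehydrobromination removes the most acidic proton (C2–H, flanked by bromine and the acetal carbon) with loss of the primary bromide, and one equivalent of base at low temperature stops before a second elimination to the alkyne.

Step 5
Reactants: 9 2-bromo-3,3-diethoxyprop-1-ene, 10 acetone
Product: 13 3-(diethoxymethyl)-2-methylbut-3-en-2-yl acetate, via vinyllithium 11 (not isolated), via lithium alkoxide 12 (not isolated)
Conditions: n-BuLi (1.05 equiv), THF, −78 °C; 10 (1.2 equiv), −78 °C; Ac2O (1.5 equiv), −78 °C → rt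
Reagents that add atoms: acetic anhydride, CC(=O)OC(C)=O
Why: Bromine–lithium exchange gives an acrolein α-anion equivalent that adds 1,2 to acetone, and the tertiary lithium alkoxide is acetylated in the same flask, which avoids a sluggish esterification of a hindered tertiary alcohol; no stereocentre.

Step 6
Reactants: 13 3-(diethoxymethyl)-2-methylbut-3-en-2-yl acetate
Product: 14 3-formyl-2-methylbut-3-en-2-yl acetate
Conditions: 10 % aq. oxalic acid on SiO2, CH2Cl2, rt; used at once
Reagents that add atoms: water, O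
Why: Mild acid-catalysed acetal hydrolysis, in which the conjugated acetal ionises far faster than the tertiary allylic acetate, which is then deactivated by the new formyl group; no stereocentre.

Step 7
Reactants: 6 clusiaphenone B, 14 3-formyl-2-methylbut-3-en-2-yl acetate
Product: 17 adamantanol, via dienone enal 15 (not isolated), via caesium enolate aldehyde 16 (not isolated)
Conditions: 14 (1.5 equiv), 2,7-bis[(O(9)-allylcinchoninium-N-yl)methyl]naphthalene dibromide (25 mol %), CsOH·H2O (5 equiv), 4 Å MS, CH2Cl2, −50 °C; then aq. HCl; recrystallise to raise ee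
Reagents that add atoms: none
Why: Alkylative dearomatisation–annulation in which, within the chiral ion pair, one of the two homotopic prenylated carbons of 6 attacks the methylene terminus of 14 (intermolecular Michael addition, then E1cB loss of acetate; sets C5), the other prenylated carbon closes the ring by intramolecular Michael addition onto the new β,β-dimethyl enal (cis bridging is the only geometric option; sets C1), C7 is protonated on its open exo face so the formyl group of 16 is endo (sets C7), and aldol addition of C3 to that formyl group locks everything in the cage.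

Step 8
Reactants: 17 adamantanol, 18 vinylmagnesium bromide
Product: 21 7-endo-(1-hydroxyprop-2-enyl) triketone, via cerium alkoxide 19 (not isolated), via cerium enolate aldehyde 20 (not isolated)
Conditions: 18 (4 equiv), CeCl3 (anhydrous, 4 equiv), THF, −78 → 0 °C; then sat. aq. NH4Cl
Reagents that add atoms: none
Why: Retro-aldol–carbonyl vinylation in which the first equivalent of the weakly basic vinylcerium reagent deprotonates the carbinol (the only acidic proton of 17) to alkoxide 19, this fragments at C3–C10 to the dichlorocerium triketone enolate 20 (driven by the stabilised enolate) and the released 7-endo aldehyde is captured by 1,2-addition faster than it can enolise, so the endo C7 configuration is kept while the new C10 carbinol centre forms as an irrelevant mixture removed in step 11.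

Step 9
Reactants: 21 7-endo-(1-hydroxyprop-2-enyl) triketone
Product: 22 C4 methyl enol ether of 21
Conditions: TMSCHN2 (3 equiv), i-Pr2NEt, MeCN/MeOH (9:1), 0 °C → rt
Reagents that add atoms: trimethylsilyldiazomethane, C[Si](C)(C)C=[N+]=[N-]
Why: O-Methylation of the strongly acidic triketone enol (a vinylogous carboxylic acid) at the less hindered C4 oxygen masks the C3 nucleophile so that it cannot re-close onto the side chain in step 11, while the neutral secondary alcohol and all stereocentres are untouched.

Step 10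
Reactants: 22 C4 methyl enol ether of 21
Product: 23 allylic acetate
Conditions: Ac2O, Et3N, DMAP (cat.), CH2Cl2, rt
Reagents that add atoms: acetic anhydride, CC(=O)OC(C)=O
Why: DMAP-catalysed acylation of the secondary allylic alcohol installs the leaving group for the reduction, with the vinylogous ester and ketones inert; no stereocentre of the core is touched.

Step 11
Reactants: 23 allylic acetate
Product: 24 7-endo-allyl methyl enol ether
Conditions: Pd2(dba)3 (5 mol %, dba = dibenzylideneacetone), n-Bu3P (20 mol %), HCO2NH4 (5 equiv), 1,4-dioxane, 90 °C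
Reagents that add atoms: none
Why: Tsuji formate reduction, in which zerovalent palladium ionises the allylic acetate and formate-derived hydride is delivered to the more substituted allyl terminus to give the terminal alkene; C7 lies outside the allyl unit and keeps its endo configuration, and the mixed C10 centre disappears.

Step 12
Reactants: 24 7-endo-allyl methyl enol ether, 25 2-methyl-2-butene
Product: 26 O-methyl-7-epi-clusianone
Conditions: second-generation Grubbs catalyst [1,3-bis(2,4,6-trimethylphenyl)imidazolidin-2-ylidene](PCy3)Cl2Ru=CHPh (10 mol %), 25 (co-solvent), CH2Cl2, 40 °C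
Reagents that add atoms: none
Why: Olefin cross-metathesis of the terminal alkene with excess 2-methyl-2-butene converts allyl into prenyl, the existing prenyl groups undergoing only degenerate exchange; no stereocentre is touched.

Step 13
Reactants: 26 O-methyl-7-epi-clusianone
Product: 27 7-epi-clusianone
Conditions: 1 M aq. LiOH, 1,4-dioxane, 90 °C; then aq. HCl
Reagents that add atoms: lithium hydroxide, [Li+].[OH-]
Why: Vinylogous ester hydrolysis by conjugate addition–elimination of hydroxide (loss of methoxide) frees the chelated triketone enol, and neither the quaternary bridgeheads nor the non-enolisable C7 can epimerise.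

## Compound list

1 | phloroglucinol (benzene-1,3,5-triol) | Oc1cc(O)cc(O)c1 | starting material
2 | benzoyl chloride | O=C(Cl)c1ccccc1 | starting material
3 | 2,4,6-trihydroxybenzophenone | O=C(c1ccccc1)c1c(O)cc(O)cc1O | intermediate
4 | prenyl bromide (1-bromo-3-methylbut-2-ene) | CC(C)=CCBr | starting material
5 | monoprenyl phenol: 2,4,6-trihydroxy-3-(3-methylbut-2-enyl)benzophenone | CC(C)=CCc1c(O)cc(O)c(C(=O)c2ccccc2)c1O | intermediate
6 | clusiaphenone B: 2,4,6-trihydroxy-3,5-bis(3-methylbut-2-enyl)benzophenone | CC(C)=CCc1c(O)c(CC=C(C)C)c(O)c(C(=O)c2ccccc2)c1O | intermediate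
7 | acrolein diethyl acetal (3,3-diethoxyprop-1-ene) | C=CC(OCC)OCC | starting material
8 | 2,3-dibromo-1,1-diethoxypropane (racemic) | BrCC(Br)C(OCC)OCC | intermediate
9 | 2-bromo-3,3-diethoxyprop-1-ene | C=C(Br)C(OCC)OCC | intermediate
10 | acetone | CC(C)=O | starting material
11 | vinyllithium: (3,3-diethoxyprop-1-en-2-yl)lithium | [Li]C(=C)C(OCC)OCC | intermediate
12 | lithium alkoxide: lithium 3-(diethoxymethyl)-2-methylbut-3-en-2-olate | [Li+].[O-]C(C)(C)C(=C)C(OCC)OCC | intermediate
13 | 3-(diethoxymethyl)-2-methylbut-3-en-2-yl acetate | CC(=O)OC(C)(C)C(=C)C(OCC)OCC | intermediate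
14 | 3-formyl-2-methylbut-3-en-2-yl acetate (2-(2-acetoxypropan-2-yl)acrolein) | CC(=O)OC(C)(C)C(=C)C=O | intermediate
15 | dienone enal: 2-benzoyl-6-(2-formyl-3-methylbut-2-enyl)-3,5-dihydroxy-4,6-bis(3-methylbut-2-enyl)cyclohexa-2,4-dien-1-one, quaternary carbon configured as C5 of 27 (present in the flask as its enolate) | CC(C)=CC[C@]1(CC(C=O)=C(C)C)C(=O)C(C(=O)c2ccccc2)=C(O)C(CC=C(C)C)=C1O | intermediate
16 | caesium enolate aldehyde: caesium enolate of 3-benzoyl-7-endo-formyl-8,8-dimethyl-1,5-bis(3-methylbut-2-enyl)bicyclo[3.3.1]nonane-2,4,9-trione, C1/C5/C7 as in 27 | [Cs+].O=C[C@H]1C[C@@]2(CC=C(C)C)C(=O)C(C(=O)c3ccccc3)=C([O-])[C@](CC=C(C)C)(C2=O)C1(C)C | intermediate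
17 | adamantanol: 1-benzoyl-8-hydroxy-6,6-dimethyl-3,5-bis(3-methylbut-2-enyl)adamantane-2,4,9-trione, i.e. the cage in which C10 (CHOH, configuration not assigned) links C7 and C3; C1/C5/C7 as in 27 | OC1[C@H]2C[C@@]3(CC=C(C)C)C(=O)[C@]1(C(=O)c4ccccc4)C(=O)[C@](CC=C(C)C)(C3=O)C2(C)C | intermediate
18 | vinylmagnesium bromide | C=C[Mg]Br | starting material
19 | cerium alkoxide: O-dichlorocerium derivative of 17 | Cl[Ce](Cl)OC1[C@H]2C[C@@]3(CC=C(C)C)C(=O)[C@]1(C(=O)c4ccccc4)C(=O)[C@](CC=C(C)C)(C3=O)C2(C)C | intermediate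
20 | cerium enolate aldehyde: O-dichlorocerium enolate of 3-benzoyl-7-endo-formyl-8,8-dimethyl-1,5-bis(3-methylbut-2-enyl)bicyclo[3.3.1]nonane-2,4,9-trione, C1/C5/C7 as in 27 | O=C[C@H]1C[C@@]2(CC=C(C)C)C(=O)C(C(=O)c3ccccc3)=C(O[Ce](Cl)Cl)[C@](CC=C(C)C)(C2=O)C1(C)C | intermediate
21 | 3-benzoyl-7-endo-(1-hydroxyprop-2-enyl)-8,8-dimethyl-1,5-bis(3-methylbut-2-enyl)bicyclo[3.3.1]nonane-2,4,9-trione, chelated enol, C1/C5/C7 as in 27, C10 epimer mixture | C=CC(O)[C@H]1C[C@@]2(CC=C(C)C)C(=O)/C(=C(/O)c3ccccc3)C(=O)[C@](CC=C(C)C)(C2=O)C1(C)C | intermediate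
22 | C4 methyl enol ether of 21: 3-benzoyl-7-endo-(1-hydroxyprop-2-enyl)-4-methoxy-8,8-dimethyl-1,5-bis(3-methylbut-2-enyl)bicyclo[3.3.1]non-3-ene-2,9-dione, C10 epimer mixture | C=CC(O)[C@H]1C[C@@]2(CC=C(C)C)C(OC)=C(C(=O)c3ccccc3)C(=O)[C@](CC=C(C)C)(C2=O)C1(C)C | intermediate
23 | allylic acetate: C10 acetate of 22, C10 epimer mixture | C=CC(OC(C)=O)[C@H]1C[C@@]2(CC=C(C)C)C(OC)=C(C(=O)c3ccccc3)C(=O)[C@](CC=C(C)C)(C2=O)C1(C)C | intermediate
24 | 7-endo-allyl-3-benzoyl-4-methoxy-8,8-dimethyl-1,5-bis(3-methylbut-2-enyl)bicyclo[3.3.1]non-3-ene-2,9-dione, C1/C5/C7 as in 27 | C=CC[C@H]1C[C@@]2(CC=C(C)C)C(OC)=C(C(=O)c3ccccc3)C(=O)[C@](CC=C(C)C)(C2=O)C1(C)C | intermediate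
25 | 2-methyl-2-butene | CC=C(C)C | starting material
26 | O-methyl-7-epi-clusianone: 3-benzoyl-4-methoxy-8,8-dimethyl-1,5,7-tris(3-methylbut-2-enyl)bicyclo[3.3.1]non-3-ene-2,9-dione, C7 prenyl endo, C1/C5/C7 as in 27 | CC(C)=CC[C@H]1C[C@@]2(CC=C(C)C)C(OC)=C(C(=O)c3ccccc3)C(=O)[C@](CC=C(C)C)(C2=O)C1(C)C | intermediate
27 | 7-epi-clusianone: (1S,5R,7S)-3-[hydroxy(phenyl)methylidene]-8,8-dimethyl-1,5,7-tris(3-methylbut-2-enyl)bicyclo[3.3.1]nonane-2,4,9-trione, C7 prenyl endo | CC(C)=CC[C@H]1C[C@@]2(CC=C(C)C)C(=O)/C(=C(/O)c3ccccc3)C(=O)[C@](CC=C(C)C)(C2=O)C1(C)C | target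

## Step count and risk

Total steps: 13. Longest linear sequence: 11 steps (7 → 27 through steps 3–13); the arene arm (steps 1–2) joins at step 7.

The three steps most likely to fail:

**Step 7** (enantioselectivity or yield of the ion-pair annulation may fall short). The fallback is a racemic cascade followed by resolution. It sets out from 6 and 14: LiN(SiMe3)2 (3 equiv) in THF at 0 °C runs the same Michael/Michael/aldol sequence without a chiral counter-ion. It passes through 15 and its mirror image, the ent-dienone enal F1, then through the lithium enolate aldehyde F2 and its mirror image, the ent-lithium enolate aldehyde F3. It gives 17 together with its mirror image, the ent-adamantanol F4. Preparative chiral-phase supercritical-fluid chromatography (amylose tris(3,5-dimethylphenylcarbamate), CO2/MeOH) removes F4, and the route is rejoined at 17.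

**Step 8** (addition to ring ketones, re-closure of the cage or C7 epimerisation may compete). The fallback epimerises deliberately and then restores endo by kinetic protonation. It sets out from 17: K2CO3 in MeOH at 50 °C opens the cage by retro-aldol under thermodynamic control and equilibrates C7 through the aldehyde enolate, giving after acidification the 7-exo-formyl triketone F5. TMSCHN2/i-Pr2NEt gives the 7-exo-formyl methyl enol ether F6, in which C3 can no longer re-close. t-BuMe2SiOTf/Et3N in CH2Cl2 gives the C7-exocyclic silyl enol ether F7. Bu4NF/AcOH in THF at −78 °C protonates C7 from the open exo face to give the 7-endo-formyl methyl enol ether F8. This is treated crude with vinylmagnesium bromide/CeCl3 at −78 °C, and the route is rejoined at 22.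

**Step 11** (wrong regiochemistry of hydride delivery or diene formation). The fallback builds the prenyl group by homologation and olefination, without allyl–palladium chemistry. It sets out from 17: Me3SiCH2MgCl/CeCl3 (4 equiv each) in THF, −78 → 0 °C, triggers the same retro-aldol as in step 8 and adds to the released 7-endo aldehyde to give the β-hydroxysilane F9. KH (3 equiv) in THF, 0 °C → rt, then effects Peterson syn-elimination to the 7-endo-vinyl triketone F10. TMSCHN2/i-Pr2NEt gives the vinyl methyl enol ether F11. 9-BBN in THF at rt hydroborates only the monosubstituted alkene to the B-alkyl-9-BBN adduct F12, which NaBO3·4H2O oxidises to the primary alcohol F13. Dess–Martin periodinane gives the homologated aldehyde F14. Wittig reaction with Ph3P=CMe2 (from isopropyltriphenylphosphonium iodide and n-BuLi) at −78 °C rejoins the route at 26.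

## Further compounds

F1 | step 7 | ent-dienone enal (mirror image of 15) | CC(C)=CC[C@@]1(CC(C=O)=C(C)C)C(=O)C(C(=O)c2ccccc2)=C(O)C(CC=C(C)C)=C1O
F2 | step 7 | lithium enolate aldehyde (lithium enolate of the 7-endo-formyl triketone, C1/C5/C7 as in 27) | [Li+].O=C[C@H]1C[C@@]2(CC=C(C)C)C(=O)C(C(=O)c3ccccc3)=C([O-])[C@](CC=C(C)C)(C2=O)C1(C)C
F3 | step 7 | ent-lithium enolate aldehyde (mirror image of F2) | [Li+].O=C[C@@H]1C[C@]2(CC=C(C)C)C(=O)C(C(=O)c3ccccc3)=C([O-])[C@@](CC=C(C)C)(C2=O)C1(C)C
F4 | step 7 | ent-adamantanol (mirror image of 17) | OC1[C@@H]2C[C@]3(CC=C(C)C)C(=O)[C@@]1(C(=O)c4ccccc4)C(=O)[C@@](CC=C(C)C)(C3=O)C2(C)C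
F5 | step 8 | 7-exo-formyl triketone (C7 epimer of the 7-endo-formyl triketone, chelated enol) | O=C[C@@H]1C[C@@]2(CC=C(C)C)C(=O)/C(=C(/O)c3ccccc3)C(=O)[C@](CC=C(C)C)(C2=O)C1(C)C
F6 | step 8 | 7-exo-formyl methyl enol ether (C4-OMe) | O=C[C@@H]1C[C@@]2(CC=C(C)C)C(OC)=C(C(=O)c3ccccc3)C(=O)[C@](CC=C(C)C)(C2=O)C1(C)C
F7 | step 8 | C7-exocyclic silyl enol ether (tert-butyldimethylsilyloxymethylidene at C7, C4-OMe, E/Z mixture) | CC(C)(C)[Si](C)(C)OC=C1C[C@@]2(CC=C(C)C)C(OC)=C(C(=O)c3ccccc3)C(=O)[C@](CC=C(C)C)(C2=O)C1(C)C
F8 | step 8 | 7-endo-formyl methyl enol ether (C4-OMe) | O=C[C@H]1C[C@@]2(CC=C(C)C)C(OC)=C(C(=O)c3ccccc3)C(=O)[C@](CC=C(C)C)(C2=O)C1(C)C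
F9 | step 11 | β-hydroxysilane (7-endo-(1-hydroxy-2-trimethylsilylethyl) triketone, chelated enol, C10 epimer mixture) | C[Si](C)(C)CC(O)[C@H]1C[C@@]2(CC=C(C)C)C(=O)/C(=C(/O)c3ccccc3)C(=O)[C@](CC=C(C)C)(C2=O)C1(C)C
F10 | step 11 | 7-endo-vinyl triketone (chelated enol) | C=C[C@H]1C[C@@]2(CC=C(C)C)C(=O)/C(=C(/O)c3ccccc3)C(=O)[C@](CC=C(C)C)(C2=O)C1(C)C
F11 | step 11 | vinyl methyl enol ether (7-endo-vinyl, C4-OMe) | C=C[C@H]1C[C@@]2(CC=C(C)C)C(OC)=C(C(=O)c3ccccc3)C(=O)[C@](CC=C(C)C)(C2=O)C1(C)C
F12 | step 11 | B-alkyl-9-BBN adduct (2-(9-borabicyclo[3.3.1]nonan-9-yl)ethyl at C7 endo, C4-OMe) | C1CC2CCCC(C1)B2CC[C@H]3C[C@@]4(CC=C(C)C)C(OC)=C(C(=O)c5ccccc5)C(=O)[C@](CC=C(C)C)(C4=O)C3(C)C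
F13 | step 11 | primary alcohol (7-endo-(2-hydroxyethyl), C4-OMe) | OCC[C@H]1C[C@@]2(CC=C(C)C)C(OC)=C(C(=O)c3ccccc3)C(=O)[C@](CC=C(C)C)(C2=O)C1(C)C
F14 | step 11 | homologated aldehyde (7-endo-(2-oxoethyl), C4-OMe) | O=CC[C@H]1C[C@@]2(CC=C(C)C)C(OC)=C(C(=O)c3ccccc3)C(=O)[C@](CC=C(C)C)(C2=O)C1(C)C
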